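The cyclohexene ring C1–C6 is treated as a carba-altropyranose: O4, O5 and O6 reproduce O2, O3 and O4 of D-altrose, C1 is the old sugar C5 and C2 takes the place of the ring oxygen. The synthesis therefore rests on forming the C2–C3 bond by a Ferrier carbocyclisation. In one operation a mercury salt hydrates the exocyclic enol ether of a methyl 6-deoxy-α-D-arabino-hex-5-enopyranoside, opens the pyranose and closes the carbocycle by aldol, leaving a C1 ketone for attaching C7 and a C3 carbinol. The precursor already carries the O5 benzoate (from benzoate opening of a sugar epoxide) and TBS ethers on the two flanking oxygens.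

Key step: step 7

Remark on numbering: carbocycles are numbered as in the target (C1 bears C7; C2 = former sugar C6; C3 = former anomeric carbon; C4, C5, C6 = former sugar C2, C3, C4); sugars keep carbohydrate numbering. TBS = tert-butyldimethylsilyl, TES = triethylsilyl.

Assumption: the aldol of step 7 should place the new C3 hydroxyl trans to the C5 benzoate and cis to O4, as is usual for this carbocyclisation; this is the C3 epimer of the target, so steps 13 and 14 invert C3.

Step 1
Reactants: 1 methyl 4,6-O-benzylidene-α-D-glucopyranoside (catalogue compound)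
Product: 3 methyl 2,3-anhydro-4,6-O-benzylidene-α-D-mannopyranoside, via 2-O-tosylate 2 (not isolated)
Conditions: NaH (2.5 equiv), N-tosylimidazole (1.1 equiv), DMF, 0 °C → rt
Reagents that add atoms: none
Why: The more acidic 2-OH is sulfonylated selectively as its alkoxide and the neighbouring 3-alkoxide then displaces the tosylate from the β-face (intramolecular Williamson-type SN2), inverting C2 and giving the β-face manno-epoxide in one pot.

Step 2
Reactants: 3 methyl 2,3-anhydro-4,6-O-benzylidene-α-D-mannopyranoside; 4 benzoic acid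
Product: 5 methyl 3-O-benzoyl-4,6-O-benzylidene-α-D-altropyranoside
Conditions: PhCO2H (3 equiv), tetrabutylammonium benzoate (0.5 equiv), DMF, 110 °C
Reagents that add atoms: none
Why: Fürst–Plattner trans-diaxial epoxide opening by a carboxylate: in the benzylidene-locked ring benzoate attacks C3 from the α-face with inversion, giving the altro 3-benzoate whose axial 2-OH is trans-diaxial to the ester and so cannot take it over.

Step 3
Reactants: 5 methyl 3-O-benzoyl-4,6-O-benzylidene-α-D-altropyranoside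
Product: 6 methyl 3-O-benzoyl-α-D-altropyranoside
Conditions: H2 (1 atm), Pd(OH)2 on carbon, EtOAc/MeOH, rt
Reagents that add atoms: none
Why: Hydrogenolysis of the benzylic acetal C–O bonds under neutral conditions frees O4 and O6 without touching the benzoate and without base that could make it migrate.

Step 4
Reactants: 6 methyl 3-O-benzoyl-α-D-altropyranoside
Product: 7 methyl 3-O-benzoyl-6-deoxy-6-iodo-α-D-altropyranoside
Conditions: I2, PPh3, imidazole, THF, rt → 50 °C
Reagents that add atoms: iodine, II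
Why: Garegg–Samuelsson (Appel-type) iodination activates only the primary 6-OH as an oxyphosphonium ion, which iodide displaces by SN2, while the hindered secondary 2- and 4-hydroxyls stay free.

Step 5
Reactants: 7 methyl 3-O-benzoyl-6-deoxy-6-iodo-α-D-altropyranoside
Product: 8 methyl 3-O-benzoyl-2,4-bis-O-TBS-6-deoxy-6-iodo-α-D-altropyranoside
Conditions: TBSOTf (3 equiv), 2,6-lutidine, CH2Cl2, 0 °C → rt
Reagents that add atoms: tert-butyldimethylsilyl trifluoromethanesulfonate, CC(C)(C)[Si](C)(C)OS(=O)(=O)C(F)(F)F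
Why: The silyl triflate with a hindered pyridine base silylates even crowded secondary alcohols, capping O2 and O4 in one step with ethers that should survive mercury salts, amide base, hot palladium coupling and Mitsunobu conditions.

Step 6
Reactants: 8 methyl 3-O-benzoyl-2,4-bis-O-TBS-6-deoxy-6-iodo-α-D-altropyranoside
Product: 9 methyl 3-O-benzoyl-2,4-bis-O-TBS-6-deoxy-α-D-arabino-hex-5-enopyranoside
Conditions: DBU, THF, reflux
Reagents that add atoms: none
Why: E2 dehydrohalogenation by the non-nucleophilic amidine removes H5 anti to iodide and gives the exocyclic enol ether, the benzoate and silyl ethers being inert to DBU in an aprotic solvent.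

Step 7
Reactants: 9 methyl 3-O-benzoyl-2,4-bis-O-TBS-6-deoxy-α-D-arabino-hex-5-enopyranoside
Product: 12 (3R)-5-(benzoyloxy)-4,6-bis(TBS-oxy)-3-hydroxycyclohexan-1-one (3-OH cis to O4 and trans to O5), via C5 hemiketal organomercurial 10 (not isolated), via open-chain mercurio keto-aldehyde 11 (not isolated)
Conditions: Hg(OCOCF3)2 (10 mol %), acetone/H2O 4:1, rt
Reagents that add atoms: water, O
Why: Ferrier carbocyclisation: Hg(OCOCF3)2 (divalent mercury) and water add across the electron-rich sugar C5=C6 enol ether (mercury on C6, hydroxyl on C5) to give hemiketal 10, which opens the pyranose and loses methanol from the anomeric carbon to give the 1,5-keto-aldehyde 11 with mercury on the methylene carbon that becomes C2. The mercury enolate of 11 adds to the aldehyde, forming C2–C3 and releasing the mercury salt for another turn, which is the established conversion of 6-deoxyhex-5-enopyranosides into 2-deoxyinososes. The ring closes in a 6-(enolendo)-exo-trig aldol, because the enolate C1=C2 lies inside the new ring and the aldehyde C=O outside it. C4, C5 and C6 are not touched, and the new C3 carbinol is set in a chair-like transition state in which the aldehyde oxygen turns away from the C5–O bond (former sugar O3), so the hydroxyl should emerge trans to the C5 benzoate and cis to the C4 silyl ether, i.e. (3R). The step needs the enolate at C2 and not at C6, which the position of the enol ether guarantees, and it needs the ketol to survive without β-elimination, which the neutral room-temperature catalytic conditions should secure.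

Step 8
Reactants: 12 (3R)-5-(benzoyloxy)-4,6-bis(TBS-oxy)-3-hydroxycyclohexan-1-one
Product: 13 (3R)-5-(benzoyloxy)-4,6-bis(TBS-oxy)-3-(TES-oxy)cyclohexan-1-one
Conditions: Et3SiCl, imidazole, CH2Cl2, 0 °C
Reagents that add atoms: chlorotriethylsilane, CC[Si](CC)(CC)Cl
Why: Silylation of the only free hydroxyl under weakly basic conditions should not trigger β-elimination of the ketol and gives an ether that can later be cleaved in the presence of the two TBS ethers.

Step 9
Reactants: 13 (3R)-5-(benzoyloxy)-4,6-bis(TBS-oxy)-3-(TES-oxy)cyclohexan-1-one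
Product: 14 (3R)-5-(benzoyloxy)-4,6-bis(TBS-oxy)-3-(TES-oxy)cyclohex-1-en-1-yl trifluoromethanesulfonate
Conditions: KN(SiMe3)2, THF, −78 °C; then PhNTf2, −78 °C
Reagents that add atoms: N-phenylbis(trifluoromethanesulfonimide), O=S(=O)(N(c1ccccc1)S(=O)(=O)C(F)(F)F)C(F)(F)F
Why: Kinetic deprotonation by the hindered amide occurs at the open C2 methylene and not at the silyloxy-bearing C6, and O-triflation of this enolate (enol triflate formation) fixes the C1=C2 double bond at low temperature before the β-silyloxy group can be expelled.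

Step 10
Reactants: 14 enol triflate; 15 (tributylstannyl)methanol
Product: 16 (3R)-[5-(benzoyloxy)-4,6-bis(TBS-oxy)-3-(TES-oxy)cyclohex-1-en-1-yl]methanol
Conditions: Pd(PPh3)4 (10 mol %), LiCl, 1,4-dioxane, 90 °C
Reagents that add atoms: none
Why: Migita–Kosugi–Stille coupling: oxidative addition of the enol triflate to zerovalent palladium, chloride exchange and transfer of the hydroxymethyl group from tin place C7 on C1 as a free primary alcohol, with esters and silyl ethers as spectators.

Step 11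
Reactants: 16 allylic alcohol; 17 benzoyl chloride
Product: 18 (3R)-[5-(benzoyloxy)-4,6-bis(TBS-oxy)-3-(TES-oxy)cyclohex-1-en-1-yl]methyl benzoate
Conditions: PhCOCl, pyridine, 4-(dimethylamino)pyridine (cat.), CH2Cl2, 0 °C
Reagents that add atoms: none
Why: Nucleophile-catalysed acylation of the only free hydroxyl, a primary allylic one, installs the O7 benzoate.

Step 12
Reactants: 18 7-O-benzoate with 3-O-TES ether
Product: 19 (3R)-[5-(benzoyloxy)-4,6-bis(TBS-oxy)-3-hydroxycyclohex-1-en-1-yl]methyl benzoate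
Conditions: pyridinium p-toluenesulfonate, MeOH/CH2Cl2, 0 °C → rt
Reagents that add atoms: none
Why: Acid-catalysed methanolysis cleaves the triethylsilyl ether much faster than the bulkier secondary TBS ethers, so only the allylic C3 hydroxyl is bared.

Step 13
Reactants: 19 (3R)-allylic alcohol
Product: 20 (3S)-[5-(benzoyloxy)-4,6-bis(TBS-oxy)-3-(chloroacetoxy)cyclohex-1-en-1-yl]methyl benzoate
Conditions: ClCH2CO2H, PPh3, diisopropyl azodicarboxylate, toluene, 0 °C → rt
Reagents that add atoms: chloroacetic acid, OC(=O)CCl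
Why: Mitsunobu reaction: the oxyphosphonium ion at C3 is displaced by chloroacetate in an SN2 step from the face opposite O4, inverting C3 from R to S, while SN2' attack is disfavoured because C1 is fully substituted and the acidic carboxylic acid keeps the hindered alcohol productive.

Step 14
Reactants: 20 (3S)-chloroacetate
Product: 21 (3S)-[5-(benzoyloxy)-4,6-bis(TBS-oxy)-3-hydroxycyclohex-1-en-1-yl]methyl benzoate
Conditions: thiourea, NaHCO3, EtOH/THF, 50 °C
Reagents that add atoms: none
Why: Thiourea S-alkylates the chloroacetate and cyclises onto its carbonyl (pseudothiohydantoin formation), releasing the C3 alcohol under near-neutral conditions that leave both benzoates in place, their neighbouring oxygens still being silylated.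

Step 15
Reactants: 21 (3S)-alcohol, 4,6-bis-O-TBS ether of the target
Product: 22 [(3S,4R,5R,6R)-5-(benzoyloxy)-3,4,6-trihydroxycyclohex-1-en-1-yl]methyl benzoate (CNP0198957.7)
Conditions: HF·pyridine, pyridine/THF, 0 °C → rt
Reagents that add atoms: none
Why: Fluoride desilylation under acidic buffering removes both TBS ethers without generating alkoxides, so the benzoates should not migrate to the neighbouring hydroxyls as they would with a basic fluoride source.

Compound list
1 | methyl 4,6-O-benzylidene-α-D-glucopyranoside ((R)-acetal, phenyl equatorial) | CO[C@@H]1[C@H](O)[C@@H](O)[C@@H]2O[C@H](c3ccccc3)OC[C@H]2O1 | starting material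
2 | methyl 4,6-O-benzylidene-2-O-(p-tolylsulfonyl)-α-D-glucopyranoside (not isolated) | CO[C@@H]1[C@H](OS(=O)(=O)c2ccc(C)cc2)[C@@H](O)[C@@H]3O[C@H](c4ccccc4)OC[C@H]3O1 | intermediate
3 | methyl 2,3-anhydro-4,6-O-benzylidene-α-D-mannopyranoside | CO[C@@H]1[C@H]2O[C@H]2[C@@H]3O[C@H](c4ccccc4)OC[C@H]3O1 | intermediate
4 | benzoic acid | OC(=O)c1ccccc1 | starting material
5 | methyl 3-O-benzoyl-4,6-O-benzylidene-α-D-altropyranoside | CO[C@@H]1[C@@H](O)[C@H](OC(=O)c2ccccc2)[C@@H]3O[C@H](c4ccccc4)OC[C@H]3O1 | intermediate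
6 | methyl 3-O-benzoyl-α-D-altropyranoside | CO[C@@H]1[C@@H](O)[C@H](OC(=O)c2ccccc2)[C@H](O)[C@@H](CO)O1 | intermediate
7 | methyl 3-O-benzoyl-6-deoxy-6-iodo-α-D-altropyranoside | CO[C@@H]1[C@@H](O)[C@H](OC(=O)c2ccccc2)[C@H](O)[C@@H](CI)O1 | intermediate
8 | methyl 3-O-benzoyl-2,4-bis-O-TBS-6-deoxy-6-iodo-α-D-altropyranoside | CO[C@@H]1[C@@H](O[Si](C)(C)C(C)(C)C)[C@H](OC(=O)c2ccccc2)[C@H](O[Si](C)(C)C(C)(C)C)[C@@H](CI)O1 | intermediate
9 | methyl 3-O-benzoyl-2,4-bis-O-TBS-6-deoxy-α-D-arabino-hex-5-enopyranoside (key-step precursor) | C=C1O[C@H](OC)[C@@H](O[Si](C)(C)C(C)(C)C)[C@H](OC(=O)c2ccccc2)[C@@H]1O[Si](C)(C)C(C)(C)C | intermediate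
10 | C5 hemiketal of 9 carrying HgOCOCF3 on C6, C5 configuration undefined (not isolated) | OC1(C[Hg]OC(=O)C(F)(F)F)O[C@H](OC)[C@@H](O[Si](C)(C)C(C)(C)C)[C@H](OC(=O)c2ccccc2)[C@@H]1O[Si](C)(C)C(C)(C)C | intermediate
11 | aldehydo-3-O-benzoyl-2,4-bis-O-TBS-6-deoxy-6-(trifluoroacetoxymercurio)-D-arabino-hexos-5-ulose (not isolated) | O=C[C@@H](O[Si](C)(C)C(C)(C)C)[C@H](OC(=O)c1ccccc1)[C@H](O[Si](C)(C)C(C)(C)C)C(=O)C[Hg]OC(=O)C(F)(F)F | intermediate
12 | (3R)-5-(benzoyloxy)-4,6-bis(TBS-oxy)-3-hydroxycyclohexan-1-one, 3-OH cis to O4, C4–C6 as in 22 (key-step product) | O=C1C[C@@H](O)[C@@H](O[Si](C)(C)C(C)(C)C)[C@H](OC(=O)c2ccccc2)[C@@H]1O[Si](C)(C)C(C)(C)C | intermediate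
13 | (3R)-5-(benzoyloxy)-4,6-bis(TBS-oxy)-3-(TES-oxy)cyclohexan-1-one | O=C1C[C@@H](O[Si](CC)(CC)CC)[C@@H](O[Si](C)(C)C(C)(C)C)[C@H](OC(=O)c2ccccc2)[C@@H]1O[Si](C)(C)C(C)(C)C | intermediate
14 | (3R)-5-(benzoyloxy)-4,6-bis(TBS-oxy)-3-(TES-oxy)cyclohex-1-en-1-yl trifluoromethanesulfonate | O=S(=O)(OC1=C[C@@H](O[Si](CC)(CC)CC)[C@@H](O[Si](C)(C)C(C)(C)C)[C@H](OC(=O)c2ccccc2)[C@@H]1O[Si](C)(C)C(C)(C)C)C(F)(F)F | intermediate
15 | (tributylstannyl)methanol | CCCC[Sn](CCCC)(CCCC)CO | starting material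
16 | (3R)-[5-(benzoyloxy)-4,6-bis(TBS-oxy)-3-(TES-oxy)cyclohex-1-en-1-yl]methanol | OCC1=C[C@@H](O[Si](CC)(CC)CC)[C@@H](O[Si](C)(C)C(C)(C)C)[C@H](OC(=O)c2ccccc2)[C@@H]1O[Si](C)(C)C(C)(C)C | intermediate
17 | benzoyl chloride | O=C(Cl)c1ccccc1 | starting material
18 | (3R)-[5-(benzoyloxy)-4,6-bis(TBS-oxy)-3-(TES-oxy)cyclohex-1-en-1-yl]methyl benzoate | O=C(OCC1=C[C@@H](O[Si](CC)(CC)CC)[C@@H](O[Si](C)(C)C(C)(C)C)[C@H](OC(=O)c2ccccc2)[C@@H]1O[Si](C)(C)C(C)(C)C)c1ccccc1 | intermediate
19 | (3R)-[5-(benzoyloxy)-4,6-bis(TBS-oxy)-3-hydroxycyclohex-1-en-1-yl]methyl benzoate (3-OH cis to O4) | O=C(OCC1=C[C@@H](O)[C@@H](O[Si](C)(C)C(C)(C)C)[C@H](OC(=O)c2ccccc2)[C@@H]1O[Si](C)(C)C(C)(C)C)c1ccccc1 | intermediate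
20 | (3S)-[5-(benzoyloxy)-4,6-bis(TBS-oxy)-3-(chloroacetoxy)cyclohex-1-en-1-yl]methyl benzoate | O=C(OCC1=C[C@H](OC(=O)CCl)[C@@H](O[Si](C)(C)C(C)(C)C)[C@H](OC(=O)c2ccccc2)[C@@H]1O[Si](C)(C)C(C)(C)C)c1ccccc1 | intermediate
21 | (3S)-[5-(benzoyloxy)-4,6-bis(TBS-oxy)-3-hydroxycyclohex-1-en-1-yl]methyl benzoate (3-OH trans to O4) | O=C(OCC1=C[C@H](O)[C@@H](O[Si](C)(C)C(C)(C)C)[C@H](OC(=O)c2ccccc2)[C@@H]1O[Si](C)(C)C(C)(C)C)c1ccccc1 | intermediate
22 | [(3S,4R,5R,6R)-5-(benzoyloxy)-3,4,6-trihydroxycyclohex-1-en-1-yl]methyl benzoate | O=C(OCC1=C[C@H](O)[C@@H](O)[C@H](OC(=O)c2ccccc2)[C@@H]1O)c1ccccc1 | target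

Total step count: 15. Longest linear sequence: 15 steps (1 → 22).

Steps most likely to fail

Step 7. The aldol may close with poor facial selectivity at C3, delivering the hydroxyl to both faces of the aldehyde, and the ketol may lose water by β-elimination if the reaction is prolonged. The fallback sets out from 12 and returns at 21; it no longer takes C3 from the aldol or from an SN2 inversion but sets it by ketone reduction. Ketol 12 and any (3S)-ketol F1 are carried unseparated through steps 8 to 12. The F1 series passes through TES ether F2, enol triflate F3, allylic alcohol F4 and 7-O-benzoate F5 and reaches 21 directly. The mixture of 19 and 21 is then oxidised with Dess–Martin periodinane (NaHCO3, CH2Cl2) to the single enone F6. NaBH4/CeCl3·7H2O in MeOH at −78 °C (Luche reduction) should reduce F6 to 21. The enone should adopt the half-chair with the C6 silyloxy group pseudo-axial (allylic strain against C7) and the C4 silyloxy group pseudo-equatorial, so axial hydride delivery should give the pseudo-equatorial C3 alcohol trans to O4. Steps 13 and 14 then fall away and the route resumes at step 15.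

Step 2. Benzoate is a weak nucleophile for a hindered ring-fused oxirane, so the opening may stall, and at the temperature required intermolecular acyl transfer may scramble the ester. The fallback sets out from 3 and returns at 8; it opens the epoxide with an alkoxide and introduces the benzoate by acylation. Sodium 4-methoxybenzyl oxide (NaH, 4-methoxybenzyl alcohol, DMF, 90 °C) should give the 3-O-(4-methoxybenzyl) altroside F7 by the same trans-diaxial attack at C3. TBSOTf/2,6-lutidine gives the 2-O-TBS ether F8, and DDQ in wet CH2Cl2 removes the benzylic ether to give the 3-alcohol F9. PhCOCl/pyridine/4-(dimethylamino)pyridine gives the 3-benzoate F10, and hydrogenolysis (H2, Pd(OH)2 on carbon) gives the 4,6-diol F11. Garegg–Samuelsson iodination gives the 6-iodide F12, and TBSOTf/2,6-lutidine silylates O4 to give 8.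

Step 9. The C2 enolate may expel the C3 silyloxy group (E1cB), proton transfer to the C6 enolate would expel the C5 benzoate, and the amide base may attack an ester. The fallback sets out from 13 and returns at 16; it avoids an enolate altogether. Condensation with N2H4·H2O (Et3N, EtOH, rt) gives hydrazone F13. Barton vinyl iodide synthesis (I2, 1,1,3,3-tetramethylguanidine, THF, 0 °C) should give vinyl iodide F14, the proton being lost from the unhindered C2. Stille coupling of F14 with 15 (Pd(PPh3)4, 1,4-dioxane, 90 °C) gives 16.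

Further compounds
F1 | step 7 | (3S)-5-(benzoyloxy)-4,6-bis(TBS-oxy)-3-hydroxycyclohexan-1-one (C3 epimer of 12) | O=C1C[C@H](O)[C@@H](O[Si](C)(C)C(C)(C)C)[C@H](OC(=O)c2ccccc2)[C@@H]1O[Si](C)(C)C(C)(C)C
F2 | step 7 | (3S)-5-(benzoyloxy)-4,6-bis(TBS-oxy)-3-(TES-oxy)cyclohexan-1-one | O=C1C[C@H](O[Si](CC)(CC)CC)[C@@H](O[Si](C)(C)C(C)(C)C)[C@H](OC(=O)c2ccccc2)[C@@H]1O[Si](C)(C)C(C)(C)C
F3 | step 7 | (3S)-5-(benzoyloxy)-4,6-bis(TBS-oxy)-3-(TES-oxy)cyclohex-1-en-1-yl trifluoromethanesulfonate | O=S(=O)(OC1=C[C@H](O[Si](CC)(CC)CC)[C@@H](O[Si](C)(C)C(C)(C)C)[C@H](OC(=O)c2ccccc2)[C@@H]1O[Si](C)(C)C(C)(C)C)C(F)(F)F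
F4 | step 7 | (3S)-[5-(benzoyloxy)-4,6-bis(TBS-oxy)-3-(TES-oxy)cyclohex-1-en-1-yl]methanol | OCC1=C[C@H](O[Si](CC)(CC)CC)[C@@H](O[Si](C)(C)C(C)(C)C)[C@H](OC(=O)c2ccccc2)[C@@H]1O[Si](C)(C)C(C)(C)C
F5 | step 7 | (3S)-[5-(benzoyloxy)-4,6-bis(TBS-oxy)-3-(TES-oxy)cyclohex-1-en-1-yl]methyl benzoate | O=C(OCC1=C[C@H](O[Si](CC)(CC)CC)[C@@H](O[Si](C)(C)C(C)(C)C)[C@H](OC(=O)c2ccccc2)[C@@H]1O[Si](C)(C)C(C)(C)C)c1ccccc1
F6 | step 7 | [5-(benzoyloxy)-4,6-bis(TBS-oxy)-3-oxocyclohex-1-en-1-yl]methyl benzoate (C4–C6 as in 22) | O=C(OCC1=CC(=O)[C@@H](O[Si](C)(C)C(C)(C)C)[C@H](OC(=O)c2ccccc2)[C@@H]1O[Si](C)(C)C(C)(C)C)c1ccccc1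
F7 | step 2 | methyl 4,6-O-benzylidene-3-O-(4-methoxybenzyl)-α-D-altropyranoside | CO[C@@H]1[C@@H](O)[C@H](OCc2ccc(OC)cc2)[C@@H]3O[C@H](c4ccccc4)OC[C@H]3O1
F8 | step 2 | methyl 4,6-O-benzylidene-3-O-(4-methoxybenzyl)-2-O-TBS-α-D-altropyranoside | CO[C@@H]1[C@@H](O[Si](C)(C)C(C)(C)C)[C@H](OCc2ccc(OC)cc2)[C@@H]3O[C@H](c4ccccc4)OC[C@H]3O1
F9 | step 2 | methyl 4,6-O-benzylidene-2-O-TBS-α-D-altropyranoside | CO[C@@H]1[C@@H](O[Si](C)(C)C(C)(C)C)[C@H](O)[C@@H]3O[C@H](c4ccccc4)OC[C@H]3O1
F10 | step 2 | methyl 3-O-benzoyl-4,6-O-benzylidene-2-O-TBS-α-D-altropyranoside | CO[C@@H]1[C@@H](O[Si](C)(C)C(C)(C)C)[C@H](OC(=O)c2ccccc2)[C@@H]3O[C@H](c4ccccc4)OC[C@H]3O1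
F11 | step 2 | methyl 3-O-benzoyl-2-O-TBS-α-D-altropyranoside | CO[C@@H]1[C@@H](O[Si](C)(C)C(C)(C)C)[C@H](OC(=O)c2ccccc2)[C@H](O)[C@@H](CO)O1
F12 | step 2 | methyl 3-O-benzoyl-2-O-TBS-6-deoxy-6-iodo-α-D-altropyranoside | CO[C@@H]1[C@@H](O[Si](C)(C)C(C)(C)C)[C@H](OC(=O)c2ccccc2)[C@H](O)[C@@H](CI)O1
F13 | step 9 | hydrazone of 13 (C=N geometry undefined) | NN=C1C[C@@H](O[Si](CC)(CC)CC)[C@@H](O[Si](C)(C)C(C)(C)C)[C@H](OC(=O)c2ccccc2)[C@@H]1O[Si](C)(C)C(C)(C)C
F14 | step 9 | (3R)-5-(benzoyloxy)-4,6-bis(TBS-oxy)-1-iodo-3-(TES-oxy)cyclohex-1-ene | IC1=C[C@@H](O[Si](CC)(CC)CC)[C@@H](O[Si](C)(C)C(C)(C)C)[C@H](OC(=O)c2ccccc2)[C@@H]1O[Si](C)(C)C(C)(C)C
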